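Readings and results are calculated for an exercise; scatter was added.

The constants are hidden, so a constant has to be read from the west run.

the same everywhere: electrophile 0.25 M
- west: nucleophile 0.29 M; run made earlier
- Wednesday's: nucleophile 0.420 M; time 2.0 d
- Monday's: nucleophile 0.330 M; time 2.0 d
- Tuesday's: nucleophile 0.550 M; time 2.0 d

- west (time / h: electrophile / %, target / %): 4.00: 80.8, 8.5; 8.00: 64.6, 9.7; 15.0: 46.1, 8.9; 25.0: 31.3, 7.2; 50.0: 15.5, 4.3

(scatter of a reading: 0.3 percentage points)



- part of the electrophile that has reacted at the end, Wednesday's
- part of the electrophile that has reacted at the end, Monday's
- part of the electrophile that has reacted at the end, Tuesday's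
- what raising the concentration of nucleophile from its lowest to its highest value here does to the part of the electrophile that has reacted (changes below 5 percentage points count as none) (it rises / no change / it falls)

What does the west run show? Electrophile falls to 15.5 % by 50.0 h. Target reads 9.7 % at 8.00 h and 4.3 % at the end, so target is a passing stage. The loss of electrophile is what to reckon.

Which law? Try electrophile meeting nucleophile, with the rate proportional to both and one nucleophile lost per electrophile lost. Then ln(share of nucleophile left / share of electrophile left) = (nucleophile charge − electrophile charge) × constant × time.

What does it give at each end of the run? The first reading gives 0.202 M⁻¹ h⁻¹. The last gives 0.280 M⁻¹ h⁻¹.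

But a constant that drifts is no constant. Why use it? Because the asked 2.0 d lies close to the last reading. The last value averages over nearly that same stretch. I call it the whole-run pairing constant, a second-order rate constant averaged from the charge to the last reading.

Where is the weak spot? One level of nucleophile cannot show the order in nucleophile, so the reckoning rests on an assumption.

What do you commit to? The same line gives 88.9 % reacted for Monday's, 95.6 % for Wednesday's and 99.0 % for Tuesday's. That is a rise of 10 percentage points, over the margin.

The forecast stands lower on each flask , with 87 % for Monday's, 93 % for Wednesday's, 97 % for Tuesday's and the verdict it rises, warning that “one nucleophile level cannot prove that order”.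

The flasks give 88.7 % for Monday's, 95.4 % for Wednesday's and 98.8 % for Tuesday's. The part reacted goes with the nucleophile: it rises, by 10 points.

    electrophile + nucleophile ⇌ acid set free + target (K = 4.40, k = 0.150 M⁻¹ h⁻¹)
    nucleophile + acid set free ⇌ protonated nucleophile, settled at all times (K = 20000 M⁻¹)
    electrophile + target → side product (k = 1.10 M⁻¹ h⁻¹)

The difference in nucleophile charge may be called the main reason for the gap between Tuesday's and Monday's. Tuesday's flask, given Monday's charge of nucleophile, reacts 88.7 % instead of 98.8 %. The further flask is Tuesday's recipe with 0.62 M of electrophile, a charge above its nucleophile. There 0.280 M⁻¹ h⁻¹ leaves 17.3 % of the electrophile, and the flask holds 16.9 %.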